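The meeting took beta, everything together at the start, as the earlier run to improve on, and had these flasks and questions before it.

| flask | starting material | fresh partner | gas | time | remark |
|---|---|---|---|---|---|
| epsilon | 0.20 M | 1.20 equiv (fed, over 20 s) | 59 mM (held) | 25 s | all else is in the flask from the start; the feed brings no volume worth counting |
| beta | 0.20 M | 1.20 equiv | 59 mM (held) | 25 s | everything together at the start |
| zeta | 0.20 M | 1.20 equiv (in portions, 4, over 20 s) | 59 mM (held) | 25 s | first portion at the start, last at 20 s |
| eta | 0.20 M (fed, over 5.0 s) | 1.20 equiv | 59 mM (held) | 25 s | all else is in the flask from the start; the feed brings no volume worth counting |
| theta | 0.20 M (fed, over 20 s) | 1.20 equiv | 59 mM (held) | 25 s | all else is in the flask from the start; the feed brings no volume worth counting |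

    starting material + coupling partner → open intermediate (k1 = 0.64 L mol⁻¹ s⁻¹)
    coupling partner + fresh partner → second intermediate (k2 = 0.71 L mol⁻¹ s⁻¹)
    open intermediate + second intermediate → target (k3 = 15 L mol⁻¹ s⁻¹)
    starting material + open intermediate → side product (k4 = 0.43 L mol⁻¹ s⁻¹)
    gas ⇌ coupling partner, rate k5*(csat - [coupling partner]) (k5 = 0.19 s⁻¹, csat = 59 mM)

- percentages count the starting material that a species holds: one side product counts as two
- at the start none of coupling partner is dissolved
- run time (epsilon): 25 s

- the flask that comes out highest in share of target in target plus side product, or "all alike" when all lie within 1.5 percentage points (epsilon / beta / zeta / eta / theta / all alike)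
- share of target in target plus side product at the end, epsilon
- share of target in target plus side product at the end, beta
- share of target in target plus side product at the end, zeta
- share of target in target plus side product at the end, eta
- share of target in target plus side product at the end, theta

I opened by saying that open intermediate has two exits, and that the ratio of their rates, which I proposed to call the branch number, is the selectivity factor, the constant of the step to target over that of the step to side product, 34.9, multiplied by second intermediate over starting material. As one side product counts as two, I went on, target and side product stand level in the share at a branch number of two, which against the full charge of starting material asks for 11.5 mM of second intermediate, or 4.78% of the fresh partner charge, so the question is how soon those turnovers are done.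

I counted them at 5.0 s, neglecting the lag of dissolving and the second intermediate lost to target. In beta, the pulls of fresh partner, 0.170 s⁻¹, and of starting material, 0.128 s⁻¹, hold coupling partner near 23.0 mM, so second intermediate reaches 19.6 mM, which is more than the level, and the branch number is 3.41. In epsilon, with fresh partner only rising, it reaches 3.75 mM, less than the level, for a branch number of 0.655. Where starting material is dosed into stocked fresh partner, second intermediate gains 5.30 mM s⁻¹ while, on this count, starting material grows in step with it, so the ratio stays level during the feed, which gives 4.62 in eta and 18.5 in theta, the highest of these. I therefore ranked theta, eta, beta, and put zeta beside epsilon, as both spread fresh partner over 20 s; these are estimated ratios during the run, not end shares.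

The author of the forecast held that “stocking the flask with fresh partner and dosing starting material (theta, then eta) favours target”, and named theta, with end shares of 51% for epsilon, 72% for beta, 56% for zeta, 78% for eta and 89% for theta. Its order from theta down to beta is the same as mine.

The flasks gave 52.0% for epsilon, 69.8% for beta, 52.6% for zeta, 72.3% for eta and 84.2% for theta, with theta highest. In epsilon at 25.0 s, the selectivity factor with 0.0214 M of second intermediate and 0.116 M of starting material gives a branch number of 6.43, up from a rate ratio of 1.7 at 11.7 s. In the neighbour flask, epsilon with 0.34 M of starting material, the same count on 0.0304 M and 0.219 M gives 4.84, and its end share is lower than epsilon's, at 42.1%.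

The numbers of this flask were chosen freely; no experiment stands behind them.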